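Flavanone locants are used: O1, C2–C4, C4a, C5–C8, C8a, and the bridge O–C1'H2–C2'H–C3'Me2 (O on C6, C2' on C5, C3' on C8). The cage is cut at C4a–C5. The key step is an intramolecular aldol addition: the methyl carbon (C4a) of the acetyl group on C8, the only enolisable position of triketone 11, adds to the strained one-carbon-bridge ketone C5 of its 6-oxabicyclo[3.2.1]octane, which closes ring A (C4a, C5, C6, C7, C8, C8a), completes the bicyclo[2.2.2]octane and creates the C5 carbinol. Enantiopure 11, acetyl anti to the ether bridge, comes from 2-methyldimedone; the pyranone is then annulated with an (S)-3-silyloxy-3-phenylpropanoyl unit that carries C2.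

Key step: step 9

Remark on the chemistry: in step 3 the lipase is assumed to acylate the (S)-alcohol faster, so that the (R)-alcohol 5 is the recovered enantiomer; its configuration is to be confirmed before it is carried on.

Step 1
Reactants: 1 2,5,5-trimethylcyclohexane-1,3-dione
Product: 2 3-(2-methylpropoxy)-2,5,5-trimethylcyclohex-2-en-1-one
Conditions: i-BuOH, TsOH·H2O (cat.), toluene, reflux, Dean–Stark
Reagents that add atoms: 2-methylpropan-1-ol, CC(C)CO
Why: Acid-catalysed condensation of the vinylogous acid with the alcohol under azeotropic removal of water (enol ether formation as used for Stork–Danheiser substrates) is reliable for 2-alkyl-1,3-diones, and since 1 is symmetric only one enol ether can form and no stereocentre arises.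

Step 2
Reactants: 2 3-(2-methylpropoxy)-2,5,5-trimethylcyclohex-2-en-1-one; 3 formaldehyde
Product: 4 rac-6-(hydroxymethyl)-3-(2-methylpropoxy)-2,5,5-trimethylcyclohex-2-en-1-one
Conditions: LiN(i-Pr)2, THF, −78 °C; HCHO (gas, from cracked paraformaldehyde), −78 → −40 °C; AcOH
Reagents that add atoms: none
Why: Kinetic deprotonation of a 3-alkoxyenone takes place only at the alpha' methylene (Stork–Danheiser enolate), and aldol addition of this enolate to monomeric formaldehyde gives the beta-hydroxy ketone, the new stereocentre (C2' of the target) arising as the racemate.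

Step 3
Reactants: 4 rac-6-(hydroxymethyl)-3-(2-methylpropoxy)-2,5,5-trimethylcyclohex-2-en-1-one
Product: 5 (6R)-6-(hydroxymethyl)-3-(2-methylpropoxy)-2,5,5-trimethylcyclohex-2-en-1-one
Conditions: Burkholderia cepacia lipase, vinyl acetate, t-BuOMe, 30 °C, run just past half conversion; chromatography
Reagents that add atoms: none
Why: Lipase-catalysed acylative kinetic resolution of a primary alcohol with a stereocentre beta to oxygen, made irreversible by vinyl acetate, leaves the slower-reacting (R)-alcohol, whose enantiomeric purity rises with conversion, and the alcohol is separated from the (S)-acetate by chromatography.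

Step 4
Reactants: 5 (6R)-6-(hydroxymethyl)-3-(2-methylpropoxy)-2,5,5-trimethylcyclohex-2-en-1-one
Product: 6 (4R)-4-(hydroxymethyl)-2,5,5-trimethylcyclohexane-1,3-dione
Conditions: 1 M HCl, THF, 0 °C → rt; used without storage
Reagents that add atoms: water, O
Why: Acid hydrolysis of the vinylogous ester (addition of water to the enol ether carbon and loss of isobutanol) frees the 2-methyl-1,3-dione under conditions too mild to dehydrate the beta-hydroxy ketone or to enolise towards C2', so the stereocentre is kept.

Step 5
Reactants: 6 (4R)-4-(hydroxymethyl)-2,5,5-trimethylcyclohexane-1,3-dione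
Product: 7 (1R,5R)-2,2,5-trimethyl-6-oxabicyclo[3.2.1]octane-4,8-dione
Conditions: PhI(OAc)2, (CF3)2CHOH, 0 °C → rt
Reagents that add atoms: none
Why: Oxidative cycloetherification by umpolung alpha-oxygenation of a 1,3-dicarbonyl with a trivalent iodine reagent: the enolised dione binds to iodine and the tethered primary hydroxyl attacks C6 in a 5-exo mode with loss of iodobenzene, geometrically the same closure as the halo-etherification of cyclohex-3-enylmethanols, so the new quaternary centre C6 can only form with the ether oxygen cis to C1' and its configuration is relayed from C2'.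

Step 6
Reactants: 7 (1R,5R)-2,2,5-trimethyl-6-oxabicyclo[3.2.1]octane-4,8-dione
Product: 8 (1R,5R)-2,2,3,5-tetramethyl-6-oxabicyclo[3.2.1]octane-4,8-dione (C3 epimers)
Conditions: LiN(SiMe3)2, THF, −78 °C; MeI, DMPU, −78 → −20 °C
Reagents that add atoms: iodomethane, CI
Why: Enolate alkylation: the C7 ketone can enolise only towards C8 because C6 is quaternary and the alpha hydrogen of the C5 ketone sits at the bridgehead C2' (Bredt's rule), the silylamide base does not add to the strained C5 carbonyl, and the configuration of the new centre is of no consequence because it is enolised again in step 7.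

Step 7
Reactants: 8 (1R,5R)-2,2,3,5-tetramethyl-6-oxabicyclo[3.2.1]octane-4,8-dione; 9 acetaldehyde
Product: 10 (1R,3R,5S)-3-(1-hydroxyethyl)-2,2,3,5-tetramethyl-6-oxabicyclo[3.2.1]octane-4,8-dione (carbinol epimers)
Conditions: KN(SiMe3)2, THF, −78 → −20 °C; MeCHO, −78 °C; AcOH, −78 °C
Reagents that add atoms: none
Why: Aldol addition of the fully substituted potassium enolate to acetaldehyde, chosen because an aldehyde can react only at carbon whereas acetylating agents would O-acylate so hindered an enolate, should take place on the exo face of C8 (syn to the one-carbon ketone bridge C5), since the endo face is covered by the O–C1'H2 bridge as in additions to other 6-oxabicyclo[3.2.1]octenes, which sets the quaternary centre with the two-carbon arm anti to the ether bridge, while the carbinol configuration is removed in step 8.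

Step 8
Reactants: 10 (1R,3R,5S)-3-(1-hydroxyethyl)-2,2,3,5-tetramethyl-6-oxabicyclo[3.2.1]octane-4,8-dione
Product: 11 (1R,3R,5S)-3-acetyl-2,2,3,5-tetramethyl-6-oxabicyclo[3.2.1]octane-4,8-dione
Conditions: Dess–Martin periodinane, CH2Cl2, 0 °C → rt
Reagents that add atoms: none
Why: Dess–Martin oxidation of the secondary alcohol, which is in equilibrium with its hemiketal to C5, gives the non-enolisable 1,3-diketone under neutral, non-nucleophilic conditions that avoid retro-aldol and retro-Claisen cleavage, and no stereocentre is touched.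

Step 9
Reactants: 11 (1R,3R,5S)-3-acetyl-2,2,3,5-tetramethyl-6-oxabicyclo[3.2.1]octane-4,8-dione
Product: 12 (1R,3S,6R,7S)-7-hydroxy-1,3,10,10-tetramethyl-4-oxatricyclo[4.3.1.0(3,7)]decane-2,9-dione (cage ketol)
Conditions: LiN(SiMe3)2 (1.05 equiv), THF, −78 → −30 °C; AcOH, −78 °C
Reagents that add atoms: none
Why: Intramolecular aldol addition: the amide base removes a proton from the acetyl methyl group (C4a), the only enolisable position because C7 lies between the quaternary carbons C6 and C8 and the alpha hydrogen of the C5 ketone is at the bridgehead C2', and the lithium enolate adds to the C5 carbonyl to form C4a–C5. The closest known reaction is the base-induced cyclisation of 4-acetylcyclohexanones to 1-hydroxybicyclo[2.2.2]octan-3-ones, helped here by release of the angle strain of the one-carbon-bridge, alpha-alkoxy ketone C5. Ring A (C4a, C5, C6, C7, C8, C8a) closes in the 6-(enolendo)-exo-trig mode, the enolate double bond C8a=C4a lying inside the new ring, which is allowed for six-membered rings. The new stereocentre C5 is fixed by the tether and by C6, C8 and C2': the arm on C8 spans the boat of the carbocycle (C5, C6, C7, C8, C3', C2') and can reach only the face of C5 anti to the ether bridge, so the hydroxyl ends up on the bridgehead axis. The step needs chemoselectivity, not stereoselectivity: one equivalent of a non-nucleophilic base, low temperature and an acidic quench keep the two non-enolisable 1,3-diketone units from retro-Claisen cleavage and the aldolate from retro-aldol opening towards C6, which would drain into a stabilised 1,3-diketonate.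

Step 10
Reactants: 12 (1R,3S,6R,7S)-7-hydroxy-1,3,10,10-tetramethyl-4-oxatricyclo[4.3.1.0(3,7)]decane-2,9-dione
Product: 13 (1R,3S,6R,7S)-1,3,10,10-tetramethyl-7-(trimethylsilyloxy)-4-oxatricyclo[4.3.1.0(3,7)]decane-2,9-dione
Conditions: N-(trimethylsilyl)imidazole, CH2Cl2, rt
Reagents that add atoms: N-(trimethylsilyl)imidazole, C[Si](C)(C)n1ccnc1
Why: Silylation of the hindered tertiary bridgehead alcohol with the neutral silyl donor N-(trimethylsilyl)imidazole does not enolise the C8a ketone, and the ether prevents O-acylation and alkoxide-driven retro-aldol opening in step 13.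

Step 11
Reactants: 14 (3S)-3-hydroxy-3-phenylpropanoic acid
Product: 16 (3S)-3-phenyl-3-(triethylsilyloxy)propanoic acid, via silyl ester 15 (not isolated)
Conditions: Et3SiCl (2.2 equiv), imidazole, DMF, 0 °C → rt; then H2O/THF, rt
Reagents that add atoms: chlorotriethylsilane, CC[Si](Cl)(CC)CC
Why: Silylation of both the alcohol and the acid followed by hydrolysis of the silyl ester, which is far more labile than the secondary silyl ether, is the standard way to a silyloxy acid, and the purchased (S) stereocentre is not involved.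

Step 12
Reactants: 16 (3S)-3-phenyl-3-(triethylsilyloxy)propanoic acid
Product: 17 1-[(3S)-3-phenyl-3-(triethylsilyloxy)propanoyl]-1H-benzotriazole
Conditions: 1H-benzotriazole, N,N'-dicyclohexylcarbodiimide (DCC), CH2Cl2, 0 °C → rt
Reagents that add atoms: 1H-benzotriazole, c1ccc2[nH]nnc2c1
Why: Carbodiimide-mediated condensation of the acid with benzotriazole gives the N-acylbenzotriazole, a neutral and isolable reagent for C-acylation of enolates, under base-free conditions that do not eliminate the beta-silyloxy group.

Step 13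
Reactants: 13 (1R,3S,6R,7S)-1,3,10,10-tetramethyl-7-(trimethylsilyloxy)-4-oxatricyclo[4.3.1.0(3,7)]decane-2,9-dione; 17 1-[(3S)-3-phenyl-3-(triethylsilyloxy)propanoyl]-1H-benzotriazole
Product: 18 (1R,3S,6R,7R)-9-hydroxy-1,3,10,10-tetramethyl-8-[(3S)-3-phenyl-3-(triethylsilyloxy)propanoyl]-7-(trimethylsilyloxy)-4-oxatricyclo[4.3.1.0(3,7)]dec-8-en-2-one (enol form of the beta-diketone)
Conditions: LiN(SiMe3)2 (2.1 equiv), THF, −78 °C; 17, −78 → −30 °C; AcOH
Reagents that add atoms: none
Why: Crossed Claisen-type C-acylation of a lithium enolate by an N-acylbenzotriazole: the C8a ketone enolises only towards C4a (C8 is quaternary, the C7 ketone has no alpha hydrogen, and loss of the C5 silyloxy group would need a bridgehead alkene), the second equivalent of base stores the product as its diketonate, low temperature disfavours E1cB loss of silanolate from the acyl donor, and the C2 stereocentre comes in unchanged.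

Step 14
Reactants: 18 (1R,3S,6R,7R)-9-hydroxy-1,3,10,10-tetramethyl-8-[(3S)-3-phenyl-3-(triethylsilyloxy)propanoyl]-7-(trimethylsilyloxy)-4-oxatricyclo[4.3.1.0(3,7)]dec-8-en-2-one
Product: 20 CNP0322161.1 (cage flavanone; 2S,5R,6S,8R,2'R in flavanone locants), via desilylated hydroxy diketone 19 (not isolated)
Conditions: CF3CO2H, CH2Cl2, H2O (2 equiv), 0 °C → rt
Reagents that add atoms: none
Why: Acid cleaves both silyl ethers and the freed C2 hydroxyl then adds to C8a of the enolised beta-diketone and water is lost (cyclodehydration of a delta-hydroxy-beta-diketone to a 2,3-dihydro-4H-pyran-4-one, the same closure as the acid work-up of Mukaiyama-aldol-type hetero-Diels–Alder adducts), the C2–O bond is never broken so the (2S) configuration is retained, and the tertiary C5 alcohol cannot eliminate or ionise because it sits at a bridgehead.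

Compound list

1 | 2,5,5-trimethylcyclohexane-1,3-dione (2-methyldimedone) | CC1C(=O)CC(C)(C)CC1=O | starting material
2 | 3-(2-methylpropoxy)-2,5,5-trimethylcyclohex-2-en-1-one | CC(C)COC1=C(C)C(=O)CC(C)(C)C1 | intermediate
3 | formaldehyde | C=O | starting material
4 | rac-6-(hydroxymethyl)-3-(2-methylpropoxy)-2,5,5-trimethylcyclohex-2-en-1-one | CC(C)COC1=C(C)C(=O)C(CO)C(C)(C)C1 | intermediate
5 | (6R)-6-(hydroxymethyl)-3-(2-methylpropoxy)-2,5,5-trimethylcyclohex-2-en-1-one | CC(C)COC1=C(C)C(=O)[C@@H](CO)C(C)(C)C1 | intermediate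
6 | (4R)-4-(hydroxymethyl)-2,5,5-trimethylcyclohexane-1,3-dione (drawn as the diketone; enolised across C1–C3) | CC1C(=O)CC(C)(C)[C@H](CO)C1=O | intermediate
7 | (1R,5R)-2,2,5-trimethyl-6-oxabicyclo[3.2.1]octane-4,8-dione | CC1(C)[C@@H]2CO[C@](C2=O)(C)C(=O)C1 | intermediate
8 | (1R,5R)-2,2,3,5-tetramethyl-6-oxabicyclo[3.2.1]octane-4,8-dione (C3 epimers) | CC1(C)[C@@H]2CO[C@](C2=O)(C)C(=O)C1C | intermediate
9 | acetaldehyde | CC=O | starting material
10 | (1R,3R,5S)-3-(1-hydroxyethyl)-2,2,3,5-tetramethyl-6-oxabicyclo[3.2.1]octane-4,8-dione (carbinol epimers; hydroxyethyl arm anti to the ether bridge) | CC1(C)[C@@H]2CO[C@](C2=O)(C)C(=O)[C@@]1(C)C(C)O | intermediate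
11 | (1R,3R,5S)-3-acetyl-2,2,3,5-tetramethyl-6-oxabicyclo[3.2.1]octane-4,8-dione (acetyl anti to the ether bridge) | CC1(C)[C@@H]2CO[C@](C2=O)(C)C(=O)[C@@]1(C)C(C)=O | intermediate
12 | (1R,3S,6R,7S)-7-hydroxy-1,3,10,10-tetramethyl-4-oxatricyclo[4.3.1.0(3,7)]decane-2,9-dione (cage ketol) | CC1(C)[C@@H]2CO[C@]3(C)C(=O)[C@@]1(C)C(=O)C[C@]23O | intermediate
13 | (1R,3S,6R,7S)-1,3,10,10-tetramethyl-7-(trimethylsilyloxy)-4-oxatricyclo[4.3.1.0(3,7)]decane-2,9-dione | CC1(C)[C@@H]2CO[C@]3(C)C(=O)[C@@]1(C)C(=O)C[C@]23O[Si](C)(C)C | intermediate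
14 | (3S)-3-hydroxy-3-phenylpropanoic acid | OC(=O)C[C@@H](c1ccccc1)O | starting material
15 | triethylsilyl (3S)-3-phenyl-3-(triethylsilyloxy)propanoate | CC[Si](CC)(CC)OC(=O)C[C@@H](c1ccccc1)O[Si](CC)(CC)CC | intermediate
16 | (3S)-3-phenyl-3-(triethylsilyloxy)propanoic acid | OC(=O)C[C@@H](c1ccccc1)O[Si](CC)(CC)CC | intermediate
17 | 1-[(3S)-3-phenyl-3-(triethylsilyloxy)propanoyl]-1H-benzotriazole | O=C(C[C@@H](c1ccccc1)O[Si](CC)(CC)CC)n1nnc2ccccc12 | intermediate
18 | (1R,3S,6R,7R)-9-hydroxy-1,3,10,10-tetramethyl-8-[(3S)-3-phenyl-3-(triethylsilyloxy)propanoyl]-7-(trimethylsilyloxy)-4-oxatricyclo[4.3.1.0(3,7)]dec-8-en-2-one | CC1(C)[C@@H]2CO[C@]3(C)C(=O)[C@@]1(C)C(O)=C(C(=O)C[C@@H](c4ccccc4)O[Si](CC)(CC)CC)[C@]23O[Si](C)(C)C | intermediate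
19 | (1R,3S,6R,7R)-7,9-dihydroxy-8-[(3S)-3-hydroxy-3-phenylpropanoyl]-1,3,10,10-tetramethyl-4-oxatricyclo[4.3.1.0(3,7)]dec-8-en-2-one | CC1(C)[C@@H]2CO[C@]3(C)C(=O)[C@@]1(C)C(O)=C(C(=O)C[C@@H](c4ccccc4)O)[C@]23O | intermediate
20 | CNP0322161.1: cage 12 carrying a (2S)-2-phenyl-2,3-dihydro-4H-pyran-4-one fused at C4a=C8a (C8a–O1, C4a–C4=O); 2S,5R,6S,8R,2'R in flavanone locants | CC1(C)[C@@H]2CO[C@]3(C)C(=O)[C@@]1(C)C1=C(C(=O)C[C@@H](c4ccccc4)O1)[C@]23O | target

Total step count: 14. Longest linear sequence: 12 steps (steps 1 to 10, 13 and 14, from 2-methyldimedone 1); steps 11 and 12 prepare the side-chain reagent 17.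

Steps most likely to fail

Step 5 (oxidative cycloetherification). The enolonium may be captured by acetate or solvent instead of the tethered hydroxyl, and the beta-hydroxy dione may dehydrate before it cyclises. The fallback reverses the polarity and runs from 6 back to 7. Hydroxylation of the enolised dione at C6 with dimethyldioxirane (acetone, −20 °C) and separation from the C2 epimer should give (2R,4R)-2-hydroxy-4-(hydroxymethyl)-2,5,5-trimethylcyclohexane-1,3-dione F1, with the tertiary hydroxyl cis to CH2OH. Appel iodination of the primary alcohol (PPh3, I2, imidazole, CH2Cl2, 0 °C) should give (2R,4S)-2-hydroxy-4-(iodomethyl)-2,5,5-trimethylcyclohexane-1,3-dione F2. AgOSO2CF3 with 2,6-di-tert-butylpyridine (CH2Cl2, rt) then assists 5-exo-tet displacement of iodide by the tertiary hydroxyl without a base strong enough for E1cB elimination, and delivers 7.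

Step 7 (quaternary centre at C8). Removal of the endo hydrogen of 8, which lies under the ether bridge, may be slow; proton transfer with acetaldehyde, retro-aldol loss from the crowded aldolate, or attack on the endo face may also intervene. The fallback makes the enolate equivalent without deprotonation and runs from 7 back to 10. Alpha-methylenation of 7 (paraformaldehyde, N-methylanilinium trifluoroacetate, THF, reflux) should give (1R,5S)-2,2,5-trimethyl-3-methylidene-6-oxabicyclo[3.2.1]octane-4,8-dione F3. Conjugate hydrosilylation ([(Ph3P)CuH]6 cat., PhMe2SiH, toluene, rt) should give the silyl enol ether (1R,5R)-4-[dimethyl(phenyl)silyloxy]-2,2,3,5-tetramethyl-6-oxabicyclo[3.2.1]oct-3-en-8-one F4. Mukaiyama aldol addition of F4 to acetaldehyde 9 (TiCl4, CH2Cl2, −78 °C), irreversible and again on the exo face, should give 10.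

Step 9 (key aldol). Closure may stall at the oxygen-bound hemiketal or stay incomplete if the aldolate reverts, and long exposure to base may open the cage by retro-aldol towards C6 or cleave a 1,3-diketone. The fallback uses a Lewis acid instead of a base and runs from 11 back to 12. Soft enolisation of the acetyl group (Me3SiOSO2CF3, Et3N, CH2Cl2, −20 °C) should give (1R,3R,5S)-2,2,3,5-tetramethyl-3-[1-(trimethylsilyloxy)ethenyl]-6-oxabicyclo[3.2.1]octane-4,8-dione F5. An intramolecular Mukaiyama aldol addition to the activated C5 ketone (TiCl4, CH2Cl2, −78 °C; aqueous work-up) then forms C4a–C5 and gives 12.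

Further compounds

F1 | step 5 | (2R,4R)-2-hydroxy-4-(hydroxymethyl)-2,5,5-trimethylcyclohexane-1,3-dione | CC1(C)[C@H](CO)C(=O)[C@@](O)(C)C(=O)C1
F2 | step 5 | (2R,4S)-2-hydroxy-4-(iodomethyl)-2,5,5-trimethylcyclohexane-1,3-dione | CC1(C)[C@H](CI)C(=O)[C@@](O)(C)C(=O)C1
F3 | step 7 | (1R,5S)-2,2,5-trimethyl-3-methylidene-6-oxabicyclo[3.2.1]octane-4,8-dione | CC1(C)[C@@H]2CO[C@](C2=O)(C)C(=O)C1=C
F4 | step 7 | (1R,5R)-4-[dimethyl(phenyl)silyloxy]-2,2,3,5-tetramethyl-6-oxabicyclo[3.2.1]oct-3-en-8-one | CC1(C)[C@@H]2CO[C@](C2=O)(C)C(O[Si](C)(C)c3ccccc3)=C1C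
F5 | step 9 | (1R,3R,5S)-2,2,3,5-tetramethyl-3-[1-(trimethylsilyloxy)ethenyl]-6-oxabicyclo[3.2.1]octane-4,8-dione | CC1(C)[C@@H]2CO[C@](C2=O)(C)C(=O)[C@@]1(C)C(=C)O[Si](C)(C)C
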